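The earlier runs and the new flask were generated by integration for substances that don't exist.

Over-reaction looks slow in the epsilon run: after 30.0 min it has given 4.2% of over-reaction product, less than the 21.3% of target.

| flask | substrate | partner | free catalyst | temperature | remark | time |
|---|---|---|---|---|---|---|
| epsilon | 0.24 M | 1.2 equiv (in portions, 3) | 0.66 mol% | 70 °C | run made earlier; portions every 10 min |  |
| east | 0.12 M | 1.20 equiv (in portions, 3) | 0.66 mol% | 70 °C | the portions of partner follow each other after 10 min, the first at the start | 2.5 h |
| north-west | 0.12 M | 1.20 equiv | 0.66 mol% | 90 °C | everything together at the start | 0.80 h |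

epsilon run (percent of the substrate charged)

| time / min | target / % | over-reaction product / % | substrate / % |
|---|---|---|---|
| 2.50 | 2.3 | 0 | 96.7 |
| 4.00 | 3.4 | 0.1 | 96.5 |
| 6.00 | 4.8 | 1.1 | 94.4 |
| 10.0 | 8.0 | 1.1 | 90.3 |
| 20.0 | 15.8 | 1.9 | 80.1 |
| 30.0 | 21.3 | 4.2 | 73.7 |

(standard deviation of a reading: 0.5 percentage points)

- the numbers in the tables scatter with a standard deviation of 0.5 percentage points
- steps thought possible: partner + free catalyst -> catalyst intermediate A; catalyst intermediate A <-> catalyst intermediate B; substrate + catalyst intermediate B <-> catalyst intermediate C; catalyst intermediate C -> free catalyst + target; target -> over-reaction product; partner -> decomposed reagent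
- the earlier runs do not show what temperature does; that part of a forecast is a guess
- no earlier run changes the charge of free catalyst; that part of a forecast is a guess

1. which one finishes higher in share of target in all that became target or over-reaction product ("neither" within 2 percentage points) (east / north-west / neither)
2. share of target in all that became target or over-reaction product, east
3. share of target in all that became target or over-reaction product, north-west

Target grew nearly evenly in epsilon, so its average over those minutes is about half its last reading, and the last readings give

k = [over-reaction product] / (average [target] × time) = 0.0131 min⁻¹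

This k is the loss constant of target: the fraction of the target present that goes over each minute, taken as first order. It is a reading, and its small peak carries a scatter of 0.5 percentage points.

Two numbers now seem not to go together. Epsilon still holds 83.5% of its products as target, yet the same k leaves east, at the same 70 °C, with 43.7%, lower than epsilon. The fraction left clears this up. For target made evenly over a time t, the fraction still target is

f = (1 − exp(−kt)) / (kt)

East runs 5.00 times as long as those epsilon readings, so kt reaches 1.97. Making that slows with time lowers f further.

North-west runs for a third of east's time, so at 90 °C it keeps the same f if k grows 3.12-fold. The runs do not show temperature; the guess here is a larger rise, which puts east ahead.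

The forecast also says east, with 33% for east, lower than the figure reckoned here, and 25% for north-west: “East should keep the higher share of target, though the temperature effect in this forecast is a guess.”

    partner + free catalyst → catalyst intermediate A (k = 4000 M⁻¹ min⁻¹, Ea = 51.0 kJ mol⁻¹)
    catalyst intermediate A ⇌ catalyst intermediate B (K = 2.10, k = 340 min⁻¹, Ea = 70.0 kJ mol⁻¹, ΔH = −51.0 kJ mol⁻¹)
    substrate + catalyst intermediate B ⇌ catalyst intermediate C (K = 200 M⁻¹, k = 13.0 M⁻¹ min⁻¹, Ea = 50.0 kJ mol⁻¹, ΔH = −13.0 kJ mol⁻¹)
    catalyst intermediate C → free catalyst + target (k = 5.80 min⁻¹, Ea = 80.0 kJ mol⁻¹)
    target → over-reaction product (k = 0.0150 min⁻¹, Ea = 116 kJ mol⁻¹)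
    partner → decomposed reagent (k = 0.00980 min⁻¹, Ea = 115 kJ mol⁻¹)
    (constants at 70 °C)

The simulation puts east ahead, with 34.2% for east, lower than the reckoned f, and 1.58% for north-west, where 0.438% of target stands beside 27.2% of over-reaction product. East at 2.50 h holds 20.6% of target and 1.6% of its partner, the limiting reagent. The neighbouring flask is east left until 4.0 h. At the k read from epsilon, the fraction left of the target standing at the end of east, over the extra 90.0 min, is

exp(−kΔt) = 30.6%

which leaves an estimated 6.30% of that target. The neighbour, with substrate at 37% against 40% in east, holds 6.04% of target, less than that estimate, beside 56.5% of over-reaction product, a share of 9.65%.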